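## The problem

Compound 14 is a benzil: a 1,2-diketone that joins a 4-methoxyphenyl group to C6 of a 2,2-dimethyl-2H-chromene. It has no stereocentre, so nothing has to be controlled in space; every difficulty is one of position on ring A. That ring is a benzene with five substituents in fixed order: oxygens at C5, C7 and C8a, the acyl carbon at C6 between two of them, and the pyran carbon C4a. Two distinctions must be made: the pyran oxygen has to be the one para to the acyl carbon, and of the two oxygens flanking the acyl group the one beside the pyran ring (C5) is a methyl ether while the other (C7) is a free phenol. Two groups are fragile: the 1,2-diketone, which is attacked by hydroxide, alkoxide and carbanions (benzilic acid rearrangement, cleavage between the carbonyls), and the chromene C3=C4 bond, an electron-rich styrene that excludes hydrogenation, strong electrophiles and hot strong acid. The feature that opens the structure is the 1,3,5-arrangement of the oxygens at C5, C7 and C8a with the acyl carbon on C6: ring A is a 2-acylphloroglucinol, the pattern a 3,5,7-triketo ester gives when it folds by Claisen condensation. Ring A, its three oxygens and the first carbonyl can therefore come from an open chain in one step, provided the second carbonyl is masked on a carbon without hydrogen. The fold leaves the two ortho hydroxyls equivalent, so the rest of the route has to break that symmetry while the pyran ring is attached.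

## Retrosynthesis

**14 to 13.** No skeletal bond is cut. The C7 phenol is covered as a methoxymethyl ether and the carbonyl next to the anisyl ring as a dimethyl ketal, giving 13. Both are acetals, so one acid treatment at the end removes both. This is preferred to any plan that carries the free diketone, because every earlier step uses base, a nucleophile or heat. The forward reaction must hydrolyse both groups without hydrating the chromene.

**13 to 12.** The O–CH3 bond at C5 is cut. In 12 the C5 hydroxyl is the only free one, so the methylation needs no selectivity. It is hydrogen-bonded to the ketone and flanked by C4a, so it needs forcing conditions.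

**12 to 10.** The C4–C4a bond is cut and the pyran ring opened, which leads through the allenyl phenol 11 back to the aryl 1,1-dimethylpropargyl ether 10. Against a condensation with an enal, this cut fixes the pyran oxygen as the para oxygen, because the ether is made before the ring. Only the choice between the two ortho carbons remains. In 10 one ortho oxygen is a free hydroxyl bonded to the ketone and the other is a MOM ether. The forward rearrangement must go to the carbon between the chelated hydroxyl and the ether oxygen.

**10 to 9.** The O–CH2OMe bond is cut. In 9 the two hydroxyls are equivalent by symmetry, so mono-protection gives one compound. A removable group is needed and not a methyl group: the oxygen left free during the rearrangement ends up at C5, which must be methylated, while the covered oxygen ends up at C7, which must be free.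

**9 to 7 and 8.** The bond between the para oxygen and the tertiary propargylic carbon is cut, giving phloroglucinol 7 and the commercial chloride 8. The para hydroxyl of 7 is the most acidic and the only one not tied to the ketone. The forward reaction must alkylate this oxygen and not an ortho oxygen or a ring carbon.

**7 to 5.** The ring bond between the acyl-bearing carbon and a neighbouring hydroxyl-bearing carbon is cut (C6–C7 of 14; C6–C5 is equivalent at this stage). This opens ring A to the triketo ester 6, whose lactone form is pyrone 5. A Friedel–Crafts acylation of a phloroglucinol would need Lewis acid that the ketal cannot bear. The polyketide cut instead makes the ring with all three oxygens and the acyl carbon in place and reduces the benzene to a side chain on a simple heterocycle. The forward reaction must fold by Claisen condensation and not by aldol addition.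

**5 to 3 and 2.** The bond between the methyl carbon of the pyrone and the side-chain ketone carbon is cut, giving commercial pyrone 3 and ester 2. The ester has no α-hydrogen and cannot quench the carbanion. The forward reaction must acylate dianion 4 at carbon.

**2 to 1.** The two ketal C–O bonds are cut, giving commercial keto ester 1. The ketal is installed first because the free ketone of 1 would be the more reactive electrophile in the acylation.

## Roads not taken

**Alternative 1:** The cut is the C3=C4 double bond of the pyran ring. Forward, diene A2, a benzaldehyde with a vinyl group at the future C4a and a 1,1-dimethylallyl ether at the future O1, is closed by the second-generation Grubbs catalyst (H2IMes)(PCy3)Cl2Ru=CHPh to chromene aldehyde A1.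
- Merits: the position of the pyran ring is fixed by substituents placed beforehand, and the closure is neutral and needs little heat. In regiochemical certainty at the pyran ring this road is better than the chosen plan.
- Weak points: A2 is a pentasubstituted benzene whose groups must be introduced one at a time. Its tertiary allyl aryl ether is hard to make and rearranges easily. After A1 the whole diketone is still missing: an anisoyl anion equivalent must be added to the aldehyde and the adduct oxidised, with the chromene alkene present.
- Comparison: the chosen plan sets symmetry and a chelation-directed rearrangement against the regiochemical certainty of this road, and it brings in both carbonyl carbons at the correct oxidation level in its second step.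

**Alternative 2:** The cut takes ring A apart at C6–C7, C4a–C5 and C7–C8. Forward, cyclobutenone A4 is heated with alkynyl ether A5. The vinylketene adds the alkyne, the adduct opens and closes by 6π electrocyclisation, and racemic phenol A3 results.
- Merits: all three ring oxygens are different from the outset (free phenol, silyl ether, methyl ether), so no selective protection is needed. Here it is superior to the chosen plan.
- Weak points: both partners need several steps each, and A4 is a sensitive vinylogous silyl ester. A3 is at the wrong oxidation level twice: the side chain needs oxidation at two carbons to become the diketone, and the prenyl group needs an oxidative cyclisation to become the chromene. The stereocentre of A3 is made only to be destroyed.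
- Comparison: the chosen plan is much shorter and needs no late oxidation of an electron-rich ring. It has to distinguish only two hydroxyls, by mono-protection of a symmetric compound.

**Alternative 3:** The cut is at both aryl–carbonyl bonds of the diketone. Forward, arene A7 is lithiated between its two MOM ethers and adds to one carbonyl of diamide A8, Grignard reagent A9 adds to the other, and acid releases diketone A6.
- Merits: it is the most convergent way to the benzil, with the aromatic ring taken from the phloroglucinol pool. In step count to the diketone it is at least as short as the chosen plan.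
- Weak points: A6 has two identical MOM ethers beside the acyl group, so the C5/C7 distinction is still open. The free diketone must then survive desilylation, base-mediated etherification, heating for the rearrangement and methylation. The acid that releases the diketone also threatens the MOM ethers, and the aryllithium is hindered on both sides.
- Comparison: the chosen plan accepts a linear sequence and sets against it that the second carbonyl stays a ketal until the last step and that the symmetry problem is solved by the same protecting group that is removed in that step.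

Key step: step 3

Assumption: the target is taken to rest as the open, hydrogen-bonded 1,2-diketone drawn and not as its cyclic hemiketal, since the second carbonyl is conjugated with the anisyl ring.

## Route

Step 1
Reactants: 1 methyl 2-(4-methoxyphenyl)-2-oxoacetate
Product: 2 methyl 2,2-dimethoxy-2-(4-methoxyphenyl)acetate
Conditions: HC(OMe)3, MeOH, H2SO4 (cat.), reflux
Reagents that add atoms: trimethyl orthoformate, COC(OC)OC; methanol, CO
Why: Acid-catalysed ketalisation of an α-keto ester, with the orthoformate removing water as methyl formate; the ester is untouched and the new quaternary carbon has no hydrogen.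

Step 2
Reactants: 3 4-hydroxy-6-methyl-2H-pyran-2-one; 2 methyl 2,2-dimethoxy-2-(4-methoxyphenyl)acetate
Product: 5 4-hydroxy-6-[3,3-dimethoxy-3-(4-methoxyphenyl)-2-oxopropyl]-2H-pyran-2-one, via dilithiated 4-hydroxy-6-methyl-2-pyrone 4 (not isolated)
Conditions: LiN(i-Pr)2 (3.2 equiv), THF, −78 → 0 °C; then 2, −78 °C → rt; AcOH
Reagents that add atoms: none
Why: Claisen-type acylation of a dianion: the second deprotonation takes place at the 6-methyl group, and this carbanion is the more nucleophilic site and attacks the non-enolisable ester. The product is deprotonated at once by the third equivalent of base, which prevents a second addition.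

Step 3
Reactants: 5 4-hydroxy-6-[3,3-dimethoxy-3-(4-methoxyphenyl)-2-oxopropyl]-2H-pyran-2-one
Product: 7 2,2-dimethoxy-2-(4-methoxyphenyl)-1-(2,4,6-trihydroxyphenyl)ethan-1-one, via open-chain methyl trioxo ester 6 (not isolated)
Conditions: Mg(OMe)2 (5 equiv), MeOH, reflux; then AcOH, 0 °C
Reagents that add atoms: none
Why: Methoxide adds to the lactone carbonyl of 5 and opens the pyrone to the methyl 3,5,7-trioxo ester 6, held as a magnesium polyenolate chelate. The carbanion at C6 of this chain (ester carbon = C1), between the two distal ketones, attacks the ester carbonyl and expels methoxide; this is a Claisen condensation of the Dieckmann type and the known course of 6-(2-oxoalkyl)-4-hydroxy-2-pyrones under these conditions. Ring A closes in a 6-exo-trig mode, forming the bond that becomes C6–C7 of 14, and the 2-acylcyclohexane-1,3,5-trione enolises to the phloroglucinol, which draws the equilibria forward. No stereocentre is formed. The selectivity needed is Claisen against aldol folding, in which the C2 carbanion would add to the C7 ketone and give a resorcylate. Magnesium chelation ties up the β-dicarbonyl units as enolates and leaves the ester as the free electrophile, and the C7 ketone is shielded by the neighbouring quaternary ketal carbon. That carbon has no hydrogen, so the masked second carbonyl can neither enolise nor serve as an electrophile during the fold.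

Step 4
Reactants: 7 2,2-dimethoxy-2-(4-methoxyphenyl)-1-(2,4,6-trihydroxyphenyl)ethan-1-one; 8 3-chloro-3-methylbut-1-yne
Product: 9 1-{2,6-dihydroxy-4-[(2-methylbut-3-yn-2-yl)oxy]phenyl}-2,2-dimethoxy-2-(4-methoxyphenyl)ethan-1-one
Conditions: DBU (1.1 equiv), CuCl2·2H2O (1 mol%), MeCN, 0 °C
Reagents that add atoms: none
Why: Copper-catalysed O-propargylation of a phenol with a tertiary propargylic chloride. The para hydroxyl is the most acidic and the only one not held by the ketone, so one equivalent of base should give the para phenoxide and hence the para ether.

Step 5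
Reactants: 9 1-{2,6-dihydroxy-4-[(2-methylbut-3-yn-2-yl)oxy]phenyl}-2,2-dimethoxy-2-(4-methoxyphenyl)ethan-1-one
Product: 10 1-{2-hydroxy-6-(methoxymethoxy)-4-[(2-methylbut-3-yn-2-yl)oxy]phenyl}-2,2-dimethoxy-2-(4-methoxyphenyl)ethan-1-one
Conditions: MOMCl (1.2 equiv), i-Pr2NEt, CH2Cl2, 0 °C
Reagents that add atoms: chloromethyl methyl ether (MOMCl), COCCl
Why: MOM ether formation under amine base. The two hydroxyls of 9 are equivalent, and once one is protected the other is locked in a hydrogen bond to the ketone and reacts much more slowly, so the mono-ether is expected.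

Step 6
Reactants: 10 1-{2-hydroxy-6-(methoxymethoxy)-4-[(2-methylbut-3-yn-2-yl)oxy]phenyl}-2,2-dimethoxy-2-(4-methoxyphenyl)ethan-1-one
Product: 12 1-[5-hydroxy-7-(methoxymethoxy)-2,2-dimethyl-2H-chromen-6-yl]-2,2-dimethoxy-2-(4-methoxyphenyl)ethan-1-one, via ortho-allenyl phenol 11 (not isolated)
Conditions: PhNEt2, 185 °C
Reagents that add atoms: none
Why: Aryl propargyl ether Claisen rearrangement to the allenyl phenol 11, then 1,5-hydrogen shift and oxa-6π electrocyclisation, the standard thermal chromene synthesis. The hydrogen bond from the free hydroxyl to the ketone fixes the ring double bonds so that the carbon between this hydroxyl and the ether oxygen is the migration terminus, as in 2-hydroxy-4-propargyloxy aryl ketones. The basic solvent spares MOM ether and ketal.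

Step 7
Reactants: 12 1-[5-hydroxy-7-(methoxymethoxy)-2,2-dimethyl-2H-chromen-6-yl]-2,2-dimethoxy-2-(4-methoxyphenyl)ethan-1-one
Product: 13 2,2-dimethoxy-1-[5-methoxy-7-(methoxymethoxy)-2,2-dimethyl-2H-chromen-6-yl]-2-(4-methoxyphenyl)ethan-1-one
Conditions: MeI, K2CO3, DMF, 40 °C
Reagents that add atoms: iodomethane (MeI), CI
Why: Williamson methylation of the only free hydroxyl; the polar aprotic solvent and excess MeI overcome the hydrogen bond to the ketone, and no other nucleophilic site is present.

Step 8
Reactants: 13 2,2-dimethoxy-1-[5-methoxy-7-(methoxymethoxy)-2,2-dimethyl-2H-chromen-6-yl]-2-(4-methoxyphenyl)ethan-1-one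
Product: 14 1-(7-hydroxy-5-methoxy-2,2-dimethyl-2H-chromen-6-yl)-2-(4-methoxyphenyl)ethane-1,2-dione
Conditions: 3 M aq. HCl, THF, 45 °C
Reagents that add atoms: water, O
Why: Acid hydrolysis of an aryl MOM ether and of a dimethyl ketal in one operation. The 4-methoxyphenyl group stabilises the oxocarbenium ion at the ketal carbon and offsets the retarding neighbouring carbonyl, and the chromene alkene, deactivated by the acyl group, should survive dilute acid at this temperature.

## Compound list

1 | methyl 2-(4-methoxyphenyl)-2-oxoacetate (methyl 4-methoxyphenylglyoxylate) | COC(=O)C(=O)c1ccc(OC)cc1 | starting material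
2 | methyl 2,2-dimethoxy-2-(4-methoxyphenyl)acetate | COC(=O)C(OC)(OC)c1ccc(OC)cc1 | intermediate
3 | 4-hydroxy-6-methyl-2H-pyran-2-one | Cc1cc(O)cc(=O)o1 | starting material
4 | dilithiated 4-hydroxy-6-methyl-2-pyrone (dianion at the hydroxyl oxygen and the methyl carbon, dilithium salt) | [Li+].[Li+].[CH2-]c1cc([O-])cc(=O)o1 | intermediate
5 | 4-hydroxy-6-[3,3-dimethoxy-3-(4-methoxyphenyl)-2-oxopropyl]-2H-pyran-2-one | COc1ccc(cc1)C(OC)(OC)C(=O)Cc1cc(O)cc(=O)o1 | intermediate
6 | methyl 8,8-dimethoxy-8-(4-methoxyphenyl)-3,5,7-trioxooctanoate (present as its magnesium chelate) | COC(=O)CC(=O)CC(=O)CC(=O)C(OC)(OC)c1ccc(OC)cc1 | intermediate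
7 | 2,2-dimethoxy-2-(4-methoxyphenyl)-1-(2,4,6-trihydroxyphenyl)ethan-1-one | COc1ccc(cc1)C(OC)(OC)C(=O)c1c(O)cc(O)cc1O | intermediate
8 | 3-chloro-3-methylbut-1-yne | CC(C)(Cl)C#C | starting material
9 | 1-{2,6-dihydroxy-4-[(2-methylbut-3-yn-2-yl)oxy]phenyl}-2,2-dimethoxy-2-(4-methoxyphenyl)ethan-1-one | COc1ccc(cc1)C(OC)(OC)C(=O)c1c(O)cc(OC(C)(C)C#C)cc1O | intermediate
10 | 1-{2-hydroxy-6-(methoxymethoxy)-4-[(2-methylbut-3-yn-2-yl)oxy]phenyl}-2,2-dimethoxy-2-(4-methoxyphenyl)ethan-1-one | COc1ccc(cc1)C(OC)(OC)C(=O)c1c(O)cc(OC(C)(C)C#C)cc1OCOC | intermediate
11 | 1-[2,4-dihydroxy-6-(methoxymethoxy)-3-(3-methylbuta-1,2-dien-1-yl)phenyl]-2,2-dimethoxy-2-(4-methoxyphenyl)ethan-1-one | COc1ccc(cc1)C(OC)(OC)C(=O)c1c(O)c(C=C=C(C)C)c(O)cc1OCOC | intermediate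
12 | 1-[5-hydroxy-7-(methoxymethoxy)-2,2-dimethyl-2H-chromen-6-yl]-2,2-dimethoxy-2-(4-methoxyphenyl)ethan-1-one | COc1ccc(cc1)C(OC)(OC)C(=O)c1c(O)c2C=CC(C)(C)Oc2cc1OCOC | intermediate
13 | 2,2-dimethoxy-1-[5-methoxy-7-(methoxymethoxy)-2,2-dimethyl-2H-chromen-6-yl]-2-(4-methoxyphenyl)ethan-1-one | COc1ccc(cc1)C(OC)(OC)C(=O)c1c(OC)c2C=CC(C)(C)Oc2cc1OCOC | intermediate
14 | 1-(7-hydroxy-5-methoxy-2,2-dimethyl-2H-chromen-6-yl)-2-(4-methoxyphenyl)ethane-1,2-dione | COc1ccc(C(=O)C(=O)c2c(O)cc3c(c2OC)C=CC(C)(C)O3)cc1 | target

## Step count and least certain steps

Total step count: 8. Longest linear sequence: 8 steps (1 → 2 → 5 → 7 → 9 → 10 → 12 → 13 → 14); 3 enters at step 2 and 8 at step 4.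

**Step 3 (key step).** The chain may fold the other way, by aldol addition of the carbanion next to the ester onto the side-chain ketone. Methoxide may also attack that ketone, which its two α-methoxy groups make more electrophilic, and cleave the chain by retro-Claisen reaction. The fallback sets out from 2 and comes back at 7, taking ring A from the aromatic pool. 1,3,5-Tris(benzyloxy)benzene F1 is lithiated between two benzyloxy groups (n-BuLi, THF, 0 °C) and acylated with ester 2 to give 2,2-dimethoxy-2-(4-methoxyphenyl)-1-[2,4,6-tris(benzyloxy)phenyl]ethan-1-one F2. Hydrogenolysis (H2, Pd/C, EtOAc) removes the three benzyl groups and gives 7.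

**Step 2.** Attack on the ester carbonyl, which sits beside a fully substituted carbon, may be slow, so that proton transfer and decay of the dianion compete with acylation. The fallback sets out from 2 and comes back at 5, replacing the acylation by an aldol addition and an oxidation. Ester 2 is reduced with i-Bu2AlH (CH2Cl2, −78 °C) to 2,2-dimethoxy-2-(4-methoxyphenyl)acetaldehyde F3. Dianion 4 adds to this far less hindered electrophile to give racemic 4-hydroxy-6-[2-hydroxy-3,3-dimethoxy-3-(4-methoxyphenyl)propyl]-2H-pyran-2-one F4, and Dess–Martin periodinane (CH2Cl2, NaHCO3) oxidises the carbinol to 5.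

**Step 4.** Alkylation may not stop at the para oxygen: a second etherification at an ortho hydroxyl, C-alkylation of the electron-rich ring, and loss of HCl from 8 can all lower the return. The fallback sets out from 7 and comes back at 10, distinguishing the oxygens by protecting groups. The para hydroxyl is silylated (i-Pr3SiCl, imidazole, DMF, 0 °C) to 1-{2,6-dihydroxy-4-[(triisopropylsilyl)oxy]phenyl}-2,2-dimethoxy-2-(4-methoxyphenyl)ethan-1-one F5. Mono-protection (MOMCl, i-Pr2NEt) gives 1-{2-hydroxy-6-(methoxymethoxy)-4-[(triisopropylsilyl)oxy]phenyl}-2,2-dimethoxy-2-(4-methoxyphenyl)ethan-1-one F6, and Bu4NF (THF, 0 °C) frees the para hydroxyl to give 1-[2,4-dihydroxy-6-(methoxymethoxy)phenyl]-2,2-dimethoxy-2-(4-methoxyphenyl)ethan-1-one F7. This compound has only one hydroxyl that is not chelated, and its propargylation with 8 under the conditions of step 4 gives 10.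

**Step 6.** Regiocontrol may be eroded: if the bulky acyl group twists out of the ring plane, the hydrogen bond weakens and migration to the carbon beside the MOM ether competes. Thermal exchange of a ketal methoxy group with the free phenol is a second risk. The fallback sets out from 9 and comes back at 12, running the rearrangement before the protection. Heating symmetric 9 (PhNEt2, 185 °C) can give only one chromene, 1-(5,7-dihydroxy-2,2-dimethyl-2H-chromen-6-yl)-2,2-dimethoxy-2-(4-methoxyphenyl)ethan-1-one F8, with closure on the freshly released para oxygen. The C7 hydroxyl of this compound is flanked only by hydrogen, while the C5 hydroxyl sits between the acyl group and C4a, so MOMCl and i-Pr2NEt should protect C7 and give 12.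

**Step 8.** The acid may hydrate or oligomerise the chromene before the deactivated ketal has hydrolysed, or the freed C7 hydroxyl may trap the oxocarbenium ion and stall the hydrolysis at a cyclic mixed ketal. The fallback sets out from 13 and comes back at 14, separating the two deprotections and avoiding Brønsted acid. Ketal exchange with acetone (I2 cat., acetone, rt) gives 1-[5-methoxy-7-(methoxymethoxy)-2,2-dimethyl-2H-chromen-6-yl]-2-(4-methoxyphenyl)ethane-1,2-dione F9. Chelation-assisted cleavage of the MOM ether ortho to the carbonyl (MgBr2·OEt2, Et2O, rt, aqueous work-up) then gives 14.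

## Further compounds

F1 | step 3 | 1,3,5-tris(benzyloxy)benzene | c1ccc(cc1)COc1cc(OCc2ccccc2)cc(OCc2ccccc2)c1
F2 | step 3 | 2,2-dimethoxy-2-(4-methoxyphenyl)-1-[2,4,6-tris(benzyloxy)phenyl]ethan-1-one | COc1ccc(cc1)C(OC)(OC)C(=O)c1c(OCc2ccccc2)cc(OCc2ccccc2)cc1OCc1ccccc1
F3 | step 2 | 2,2-dimethoxy-2-(4-methoxyphenyl)acetaldehyde | COc1ccc(cc1)C(OC)(OC)C=O
F4 | step 2 | 4-hydroxy-6-[2-hydroxy-3,3-dimethoxy-3-(4-methoxyphenyl)propyl]-2H-pyran-2-one (racemic) | COc1ccc(cc1)C(OC)(OC)C(O)Cc1cc(O)cc(=O)o1
F5 | step 4 | 1-{2,6-dihydroxy-4-[(triisopropylsilyl)oxy]phenyl}-2,2-dimethoxy-2-(4-methoxyphenyl)ethan-1-one | COc1ccc(cc1)C(OC)(OC)C(=O)c1c(O)cc(O[Si](C(C)C)(C(C)C)C(C)C)cc1O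
F6 | step 4 | 1-{2-hydroxy-6-(methoxymethoxy)-4-[(triisopropylsilyl)oxy]phenyl}-2,2-dimethoxy-2-(4-methoxyphenyl)ethan-1-one | COc1ccc(cc1)C(OC)(OC)C(=O)c1c(O)cc(O[Si](C(C)C)(C(C)C)C(C)C)cc1OCOC
F7 | step 4 | 1-[2,4-dihydroxy-6-(methoxymethoxy)phenyl]-2,2-dimethoxy-2-(4-methoxyphenyl)ethan-1-one | COc1ccc(cc1)C(OC)(OC)C(=O)c1c(O)cc(O)cc1OCOC
F8 | step 6 | 1-(5,7-dihydroxy-2,2-dimethyl-2H-chromen-6-yl)-2,2-dimethoxy-2-(4-methoxyphenyl)ethan-1-one | COc1ccc(cc1)C(OC)(OC)C(=O)c1c(O)cc2OC(C)(C)C=Cc2c1O
F9 | step 8 | 1-[5-methoxy-7-(methoxymethoxy)-2,2-dimethyl-2H-chromen-6-yl]-2-(4-methoxyphenyl)ethane-1,2-dione | COCOc1cc2OC(C)(C)C=Cc2c(OC)c1C(=O)C(=O)c1ccc(OC)cc1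
A1 | alternative 1 | 7-hydroxy-5-methoxy-2,2-dimethyl-2H-chromene-6-carbaldehyde | O=Cc1c(O)cc2OC(C)(C)C=Cc2c1OC
A2 | alternative 1 | 3-ethenyl-6-hydroxy-2-methoxy-4-[(2-methylbut-3-en-2-yl)oxy]benzaldehyde | O=Cc1c(O)cc(OC(C)(C)C=C)c(C=C)c1OC
A3 | alternative 2 | 2-[1-(tert-butyldimethylsilyloxy)-2-(4-methoxyphenyl)ethyl]-3-methoxy-4-(3-methylbut-2-enyl)-5-(triisopropylsilyloxy)phenol (racemic) | Oc1cc(O[Si](C(C)C)(C(C)C)C(C)C)c(CC=C(C)C)c(OC)c1C(O[Si](C)(C)C(C)(C)C)Cc1ccc(OC)cc1
A4 | alternative 2 | 2-(3-methylbut-2-en-1-yl)-3-[(triisopropylsilyl)oxy]cyclobut-2-en-1-one | O=C1CC(O[Si](C(C)C)(C(C)C)C(C)C)=C1CC=C(C)C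
A5 | alternative 2 | tert-butyl{[4-methoxy-1-(4-methoxyphenyl)but-3-yn-2-yl]oxy}dimethylsilane (racemic) | COC#CC(O[Si](C)(C)C(C)(C)C)Cc1ccc(OC)cc1
A6 | alternative 3 | 1-[2,6-bis(methoxymethoxy)-4-(triisopropylsilyloxy)phenyl]-2-(4-methoxyphenyl)ethane-1,2-dione | COCOc1cc(O[Si](C(C)C)(C(C)C)C(C)C)cc(OCOC)c1C(=O)C(=O)c1ccc(OC)cc1
A7 | alternative 3 | [3,5-bis(methoxymethoxy)phenoxy]triisopropylsilane | COCOc1cc(OCOC)cc(O[Si](C(C)C)(C(C)C)C(C)C)c1
A8 | alternative 3 | 1,4-dimethylpiperazine-2,3-dione | CN1CCN(C)C(=O)C1=O
A9 | alternative 3 | 4-methoxyphenylmagnesium bromide | COc1ccc([Mg]Br)cc1
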